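**Retrosynthetic overview**
1. Target 23 ⇐ silyl ether 22 ⇐ alcohol 20 + acid 21: the C8–O ester bond is made last, with inversion (Mitsunobu).
2. 20 ⇐ 17: an intramolecular Zn-Barbier allylation (C7–C8) closes the ten-membered carbocycle and converts the butenolide into the α-methylene-γ-lactone.
3. 17 ⇐ 13 + 15: the butenolide comes from acylation and ring-closing metathesis after asymmetric vinylation of the enal (sets C6).
4. 13 ⇐ 5 + CO + 10: key step, closure of the 3(2H)-furanone by C–O bond formation (tertiary OH onto C3) on a γ-hydroxy ynone assembled in the same flask.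
5. 5 ⇐ but-2-yne-1,4-diol (Red-Al/I2); 10 ⇐ (E)-3-methylpent-2-en-4-yn-1-ol (Sharpless epoxidation sets C10). Ring order: furanone, then butenolide, then the ten-membered ring.

Assumption (atom labels are germacrane numbers: C1 ketone, C3–O–C10 furanone bridge, C6/C7 lactone, C8 ester, C15 CH2OH): the Barbier ring closure is taken to give the 8S carbinol through a closed chair transition state; if it gives 8R instead, step 12 is run as a plain acylation with isobutyric anhydride/DMAP.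

**Route**

Step 1
Reactants: 1 but-2-yne-1,4-diol
Product: 2 4-[(tert-butyldiphenylsilyl)oxy]but-2-yn-1-ol
Conditions: NaH (1.0 equiv), THF, 0 °C; TBDPSCl (1.0 equiv), 0 °C → rt
Reagents that add atoms: tert-butyl(chloro)diphenylsilane, CC(C)(C)[Si](Cl)(c1ccccc1)c1ccccc1
Why: O-silylation of the sparingly soluble monosodium alkoxide gives clean monoprotection of the symmetric diol.

Step 2
Reactants: 2 4-[(tert-butyldiphenylsilyl)oxy]but-2-yn-1-ol
Product: 4 (Z)-4-[(tert-butyldiphenylsilyl)oxy]-3-iodobut-2-en-1-ol, via cyclic alkenylalanate 3 (not isolated)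
Conditions: Red-Al (1.6 equiv), THF, 0 °C → rt; then I2, −78 → 0 °C
Reagents that add atoms: iodine, II
Why: Hydroxyl-directed trans-hydroalumination of the propargylic alcohol puts Al on the distal alkyne carbon in a five-membered alkoxyalanate, and iodinolysis with retention gives the (Z)-vinyl iodide, fixing the C4=C5 geometry.

Step 3
Reactants: 4 (Z)-4-[(tert-butyldiphenylsilyl)oxy]-3-iodobut-2-en-1-ol
Product: 5 (Z)-4-[(tert-butyldiphenylsilyl)oxy]-3-iodobut-2-enal
Conditions: MnO2 (15 equiv), CH2Cl2, rt, dark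
Reagents that add atoms: none
Why: Allylic alcohol oxidation with MnO2 is neutral and keeps the Z geometry of the β-iodoenal.

Step 4
Reactants: 6 (E)-3-methylpent-2-en-4-yn-1-ol
Product: 7 [(2S,3S)-3-ethynyl-3-methyloxiran-2-yl]methanol
Conditions: Ti(OiPr)4 (10 mol%), L-(+)-DIPT (12 mol%), t-BuOOH, 4 Å MS, CH2Cl2, −20 °C
Reagents that add atoms: tert-butyl hydroperoxide, CC(C)(C)OO
Why: Sharpless asymmetric epoxidation of the 3,3-disubstituted (E)-allylic alcohol with the L-(+)-tartrate (the geraniol sense, 2S,3S) sets the C–O stereocentre that becomes C10.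

Step 5
Reactants: 7 [(2S,3S)-3-ethynyl-3-methyloxiran-2-yl]methanol
Product: 8 (R)-3-methylpent-4-yne-1,3-diol
Conditions: Red-Al (2.5 equiv), THF, −20 → 0 °C
Reagents that add atoms: none
Why: Red-Al opening of a 2,3-epoxy alcohol delivers hydride intramolecularly to C2 to give the 1,3-diol; the C3–O bond is not broken, so the tertiary centre is retained, and the alkyne is masked as its aluminium acetylide.

Step 6
Reactants: 8 (R)-3-methylpent-4-yne-1,3-diol
Product: 10 (R)-5,5-dimethoxy-3-methylpent-1-yn-3-ol, via hydroxy aldehyde 9 (not isolated)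
Conditions: TEMPO (10 mol%), PhI(OAc)2, CH2Cl2, rt; then HC(OMe)3, MeOH, PPTS, rt
Reagents that add atoms: trimethyl orthoformate, COC(OC)OC; methanol, CO
Why: Oxoammonium (TEMPO) oxidation takes the primary alcohol only, and acetalisation in the same flask protects the dehydration-prone β-hydroxy aldehyde without touching the stereocentre.

Step 7
Reactants: 5 (Z)-4-[(tert-butyldiphenylsilyl)oxy]-3-iodobut-2-enal; 10 (R)-5,5-dimethoxy-3-methylpent-1-yn-3-ol
Product: 13 (Z)-4-[(tert-butyldiphenylsilyl)oxy]-3-[(5R)-5-(2,2-dimethoxyethyl)-5-methyl-4-oxo-4,5-dihydrofuran-2-yl]but-2-enal, via ynone 11 (not isolated), via hydroxy diketone 12 (not isolated)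
Conditions: PdCl2(PPh3)2 (3 mol%), CuI (2 mol%), CO (10 bar), Et3N, THF, 25 °C, slow addition of 10; then DABCO (30 mol%), H2O, 45 °C; AcOH
Reagents that add atoms: carbon monoxide, [C-]#[O+]; water, O
Why: Proposed new method: a one-flask Pd/Cu carbonylative alkynylation of a (Z)-β-iodoenal with an enantioenriched tertiary propargylic alcohol, relayed by amine/water into a hydrative oxa-cyclisation; oxidative addition of 5, CO insertion and alkynyl transfer give γ-hydroxy ynone 11, DABCO adds to its β-carbon (C1) and is displaced by water to give hydroxy diketone 12, and the tertiary OH then closes onto the C3 carbonyl (5-exo-trig hemiketal) and dehydrates, forming the O–C3 bond of the 3(2H)-furanone with C10 untouched (configuration retained); the closest known reaction type is the Pd-catalysed carbonylative three-component synthesis of 5-aryl-2,2-dialkyl-3(2H)-furanones from aryl halides, tertiary propargylic alcohols and CO, which has not been shown for alkenyl iodides, enals or chiral acetal-bearing carbinols.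

Step 8
Reactants: 13 (Z)-4-[(tert-butyldiphenylsilyl)oxy]-3-[(5R)-5-(2,2-dimethoxyethyl)-5-methyl-4-oxo-4,5-dihydrofuran-2-yl]but-2-enal
Product: 14 (3S,4Z)-6-[(tert-butyldiphenylsilyl)oxy]-5-[(5R)-5-(2,2-dimethoxyethyl)-5-methyl-4-oxo-4,5-dihydrofuran-2-yl]hexa-1,4-dien-3-ol
Conditions: Zn(CH=CH2)2 (2.5 equiv), (−)-MIB (10 mol%), toluene, −20 → 0 °C; aq. NH4Cl
Reagents that add atoms: divinylzinc, C=C[Zn]C=C
Why: Amino-alcohol-catalysed asymmetric alkenylzinc 1,2-addition delivers the vinyl group to the Si face of the aldehyde (the sense that gives S alcohols from dialkylzincs), setting C6; the hindered furanone ketone does not react with R2Zn.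

Step 9
Reactants: 14 (3S,4Z)-6-[(tert-butyldiphenylsilyl)oxy]-5-[(5R)-5-(2,2-dimethoxyethyl)-5-methyl-4-oxo-4,5-dihydrofuran-2-yl]hexa-1,4-dien-3-ol; 15 2-(bromomethyl)prop-2-enoic acid
Product: 16 (3S,4Z)-6-[(tert-butyldiphenylsilyl)oxy]-5-[(5R)-5-(2,2-dimethoxyethyl)-5-methyl-4-oxo-4,5-dihydrofuran-2-yl]hexa-1,4-dien-3-yl 2-(bromomethyl)prop-2-enoate
Conditions: DCC, DMAP (5 mol%), CH2Cl2, −20 → 0 °C
Reagents that add atoms: none
Why: Steglich esterification acylates the bis-allylic alcohol under neutral conditions, so C6 is not ionised or epimerised.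

Step 10
Reactants: 16 (3S,4Z)-6-[(tert-butyldiphenylsilyl)oxy]-5-[(5R)-5-(2,2-dimethoxyethyl)-5-methyl-4-oxo-4,5-dihydrofuran-2-yl]hexa-1,4-dien-3-yl 2-(bromomethyl)prop-2-enoate
Product: 17 (5R)-3-(bromomethyl)-5-{(Z)-3-[(tert-butyldiphenylsilyl)oxy]-2-[(5R)-5-(2,2-dimethoxyethyl)-5-methyl-4-oxo-4,5-dihydrofuran-2-yl]prop-1-en-1-yl}furan-2(5H)-one
Conditions: Grubbs II (5 mol%), CH2Cl2 (5 mM), 40 °C
Reagents that add atoms: none
Why: Ring-closing metathesis between the vinyl group and the acrylate methylene gives the α-(bromomethyl)butenolide; the trisubstituted and push-pull alkenes do not take part and C6 is unchanged (the descriptor changes to R by CIP priority only).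

Step 11
Reactants: 17 (5R)-3-(bromomethyl)-5-{(Z)-3-[(tert-butyldiphenylsilyl)oxy]-2-[(5R)-5-(2,2-dimethoxyethyl)-5-methyl-4-oxo-4,5-dihydrofuran-2-yl]prop-1-en-1-yl}furan-2(5H)-one
Product: 20 (3aR,4S,6R,10Z,11aR)-10-{[(tert-butyldiphenylsilyl)oxy]methyl}-4-hydroxy-6-methyl-3-methylidene-3a,4,5,6-tetrahydro-6,9-epoxycyclodeca[b]furan-2,7(3H,11aH)-dione, via aldehyde 18 (not isolated), via allylzinc bromide 19 (not isolated)
Conditions: 1 M HCl, THF, 0 °C → rt; then Zn dust, THF/sat. aq. NH4Cl (2 mM), rt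
Reagents that add atoms: water, O
Why: Acetal hydrolysis followed by an intramolecular Barbier allylation: the cyclic allylzinc attacks the aldehyde through its γ-carbon C7 on the face anti to the C6 alkenyl group (sets C7, trans-lactone) through a chair Zimmerman–Traxler transition state with the tether equatorial (anti carbinol, C8 S), closing the ten-membered ring and unveiling the α-methylene lactone.

Step 12
Reactants: 20 (3aR,4S,6R,10Z,11aR)-10-{[(tert-butyldiphenylsilyl)oxy]methyl}-4-hydroxy-6-methyl-3-methylidene-3a,4,5,6-tetrahydro-6,9-epoxycyclodeca[b]furan-2,7(3H,11aH)-dione; 21 2-methylpropanoic acid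
Product: 22 (3aR,4R,6R,10Z,11aR)-10-{[(tert-butyldiphenylsilyl)oxy]methyl}-6-methyl-3-methylidene-2,7-dioxo-2,3,3a,4,5,6,7,11a-octahydro-6,9-epoxycyclodeca[b]furan-4-yl 2-methylpropanoate
Conditions: PPh3, DIAD, toluene, 0 °C → rt
Reagents that add atoms: none
Why: Mitsunobu esterification displaces the C8 oxyphosphonium by isobutyrate in an SN2 step, inverting C8 from S to the required R while forming the ester C–O bond.

Step 13
Reactants: 22 (3aR,4R,6R,10Z,11aR)-10-{[(tert-butyldiphenylsilyl)oxy]methyl}-6-methyl-3-methylidene-2,7-dioxo-2,3,3a,4,5,6,7,11a-octahydro-6,9-epoxycyclodeca[b]furan-4-yl 2-methylpropanoate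
Product: 23 (3aR,4R,6R,10Z,11aR)-10-(hydroxymethyl)-6-methyl-3-methylidene-2,7-dioxo-2,3,3a,4,5,6,7,11a-octahydro-6,9-epoxycyclodeca[b]furan-4-yl 2-methylpropanoate
Conditions: HF·pyridine, THF/pyridine, 0 °C → rt
Reagents that add atoms: none
Why: Buffered fluoride desilylation frees the C15 alcohol without adding to the α-methylene lactone or cleaving the ester.

**Compound list**
1 | but-2-yne-1,4-diol | OCC#CCO | starting material
2 | 4-[(tert-butyldiphenylsilyl)oxy]but-2-yn-1-ol | OCC#CCO[Si](c1ccccc1)(c1ccccc1)C(C)(C)C | intermediate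
3 | sodium cyclic (Z)-alkenylalanate (2,5-dihydro-1,2-oxaluminole ate complex; Al carries two 2-methoxyethoxy groups and is bonded to O-1 and to the alkene carbon bearing CH2OTBDPS) | [Na+].COCCO[Al-]1(OCCOC)OCC=C1CO[Si](c1ccccc1)(c1ccccc1)C(C)(C)C | intermediate
4 | (Z)-4-[(tert-butyldiphenylsilyl)oxy]-3-iodobut-2-en-1-ol | OC/C=C(/CO[Si](c1ccccc1)(c1ccccc1)C(C)(C)C)I | intermediate
5 | (Z)-4-[(tert-butyldiphenylsilyl)oxy]-3-iodobut-2-enal | O=C/C=C(/CO[Si](c1ccccc1)(c1ccccc1)C(C)(C)C)I | intermediate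
6 | (E)-3-methylpent-2-en-4-yn-1-ol | C#C/C(C)=C/CO | starting material
7 | [(2S,3S)-3-ethynyl-3-methyloxiran-2-yl]methanol | C#C[C@]1(C)O[C@H]1CO | intermediate
8 | (R)-3-methylpent-4-yne-1,3-diol | C#C[C@@](C)(CCO)O | intermediate
9 | (R)-3-hydroxy-3-methylpent-4-ynal | C#C[C@@](C)(CC=O)O | intermediate
10 | (R)-5,5-dimethoxy-3-methylpent-1-yn-3-ol | C#C[C@@](C)(CC(OC)OC)O | intermediate
11 | (2Z,7R)-3-{[(tert-butyldiphenylsilyl)oxy]methyl}-7-hydroxy-9,9-dimethoxy-7-methyl-4-oxonon-2-en-5-ynal | O=C/C=C(/CO[Si](c1ccccc1)(c1ccccc1)C(C)(C)C)C(=O)C#C[C@@](C)(CC(OC)OC)O | intermediate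
12 | (2Z,7R)-3-{[(tert-butyldiphenylsilyl)oxy]methyl}-7-hydroxy-9,9-dimethoxy-7-methyl-4,6-dioxonon-2-enal | O=C/C=C(/CO[Si](c1ccccc1)(c1ccccc1)C(C)(C)C)C(=O)CC(=O)[C@@](C)(CC(OC)OC)O | intermediate
13 | (Z)-4-[(tert-butyldiphenylsilyl)oxy]-3-[(5R)-5-(2,2-dimethoxyethyl)-5-methyl-4-oxo-4,5-dihydrofuran-2-yl]but-2-enal | O=C/C=C(/CO[Si](c1ccccc1)(c1ccccc1)C(C)(C)C)C1=CC(=O)[C@@](C)(CC(OC)OC)O1 | intermediate
14 | (3S,4Z)-6-[(tert-butyldiphenylsilyl)oxy]-5-[(5R)-5-(2,2-dimethoxyethyl)-5-methyl-4-oxo-4,5-dihydrofuran-2-yl]hexa-1,4-dien-3-ol | C=C[C@H](O)/C=C(/CO[Si](c1ccccc1)(c1ccccc1)C(C)(C)C)C1=CC(=O)[C@@](C)(CC(OC)OC)O1 | intermediate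
15 | 2-(bromomethyl)prop-2-enoic acid | C=C(CBr)C(=O)O | starting material
16 | (3S,4Z)-6-[(tert-butyldiphenylsilyl)oxy]-5-[(5R)-5-(2,2-dimethoxyethyl)-5-methyl-4-oxo-4,5-dihydrofuran-2-yl]hexa-1,4-dien-3-yl 2-(bromomethyl)prop-2-enoate | C=C[C@H](OC(=O)C(=C)CBr)/C=C(/CO[Si](c1ccccc1)(c1ccccc1)C(C)(C)C)C1=CC(=O)[C@@](C)(CC(OC)OC)O1 | intermediate
17 | (5R)-3-(bromomethyl)-5-{(Z)-3-[(tert-butyldiphenylsilyl)oxy]-2-[(5R)-5-(2,2-dimethoxyethyl)-5-methyl-4-oxo-4,5-dihydrofuran-2-yl]prop-1-en-1-yl}furan-2(5H)-one | BrCC1=C[C@H](OC1=O)/C=C(/CO[Si](c1ccccc1)(c1ccccc1)C(C)(C)C)C1=CC(=O)[C@@](C)(CC(OC)OC)O1 | intermediate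
18 | (5R)-3-(bromomethyl)-5-{(Z)-3-[(tert-butyldiphenylsilyl)oxy]-2-[(5R)-5-methyl-4-oxo-5-(2-oxoethyl)-4,5-dihydrofuran-2-yl]prop-1-en-1-yl}furan-2(5H)-one | BrCC1=C[C@H](OC1=O)/C=C(/CO[Si](c1ccccc1)(c1ccccc1)C(C)(C)C)C1=CC(=O)[C@@](C)(CC=O)O1 | intermediate
19 | allylzinc bromide of 18 (ZnBr in place of Br on the butenolide CH2) | Br[Zn]CC1=C[C@H](OC1=O)/C=C(/CO[Si](c1ccccc1)(c1ccccc1)C(C)(C)C)C1=CC(=O)[C@@](C)(CC=O)O1 | intermediate
20 | (3aR,4S,6R,10Z,11aR)-10-{[(tert-butyldiphenylsilyl)oxy]methyl}-4-hydroxy-6-methyl-3-methylidene-3a,4,5,6-tetrahydro-6,9-epoxycyclodeca[b]furan-2,7(3H,11aH)-dione (8-epi alcohol) | C=C1C(=O)O[C@@H]2/C=C(/CO[Si](c4ccccc4)(c4ccccc4)C(C)(C)C)C3=CC(=O)[C@@](C)(C[C@H](O)[C@@H]12)O3 | intermediate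
21 | 2-methylpropanoic acid | CC(C)C(=O)O | starting material
22 | (3aR,4R,6R,10Z,11aR)-10-{[(tert-butyldiphenylsilyl)oxy]methyl}-6-methyl-3-methylidene-2,7-dioxo-2,3,3a,4,5,6,7,11a-octahydro-6,9-epoxycyclodeca[b]furan-4-yl 2-methylpropanoate | C=C1C(=O)O[C@@H]2/C=C(/CO[Si](c4ccccc4)(c4ccccc4)C(C)(C)C)C3=CC(=O)[C@@](C)(C[C@@H](OC(=O)C(C)C)[C@@H]12)O3 | intermediate
23 | (3aR,4R,6R,10Z,11aR)-10-(hydroxymethyl)-6-methyl-3-methylidene-2,7-dioxo-2,3,3a,4,5,6,7,11a-octahydro-6,9-epoxycyclodeca[b]furan-4-yl 2-methylpropanoate (CNP0176924.3) | C=C1C(=O)O[C@@H]2/C=C(/CO)C3=CC(=O)[C@@](C)(C[C@@H](OC(=O)C(C)C)[C@@H]12)O3 | target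

**Step count and risks**
Total steps: 13. Longest linear sequence: 10 steps (1 → 5 through steps 1–3, or 6 → 10 through steps 4–6, then steps 7–13).

Step 7 (the proposed new step). The electron-poor alkenyl–Pd may couple directly with the alkyne before CO inserts, and the enal or acetal may not tolerate the amine/water stage. The fallback uses known chemistry and sets out from 5 and 10. The carbonylative Sonogashira coupling is run as a separate conventional step (copper-free Pd/Xantphos, CO 10 bar, Et3N) and ynone 11 is isolated. The furanone is then closed in a second step with a cationic gold(I) catalyst ((p-CF3C6H4)3PAuCl/AgOTf, toluene, rt), the established cycloisomerisation of γ-hydroxy alkynones through π-activation instead of conjugate hydration. The route is rejoined at 13, and no compound outside the list is made (F0).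

Step 11. The ten-membered ring may lose out to oligomerisation, the β-alkoxy aldehyde 18 may eliminate, and the C8 epimer ratio is uncertain. The fallback changes the order of ring construction and sets out from 5, with 10, 15 and 21. Vinylation of 5 with (−)-MIB/divinylzinc gives (3S,4Z)-6-[(tert-butyldiphenylsilyl)oxy]-5-iodohexa-1,4-dien-3-ol F1. Esterification with 15 gives the 2-(bromomethyl)acrylate F2, and metathesis (Grubbs II) gives the iodoalkenyl bromomethyl butenolide F3. An intermolecular Zn/NH4Cl Barbier reaction of F3 with hydroxy aldehyde 9 (released from 10 with dilute acid) gives the acyclic α-methylene lactone diol F4, with C7 anti to C6 and the anti (8S) carbinol. Mitsunobu esterification with 21 gives isobutyrate F5. The ten-membered ring is then closed together with the furanone by an intramolecular carbonylative alkynylation/hydrative cyclisation of F5 at high dilution (conditions of step 7), rejoining the route at 22.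

Step 12. Mitsunobu activation next to the acidic, allylic C7–H may give elimination or incomplete inversion. The fallback sets out from 20 and replaces the redox condensation by a sulfonate displacement. MsCl/Et3N gives the methanesulfonate F6, which is displaced with caesium 2-methylpropanoate/18-crown-6 in toluene (SN2, inversion) to rejoin the route at 22.

**Further compounds**
F0 | step 7 | none | none
F1 | step 11 | (3S,4Z)-6-[(tert-butyldiphenylsilyl)oxy]-5-iodohexa-1,4-dien-3-ol | C=C[C@H](O)/C=C(/CO[Si](c1ccccc1)(c1ccccc1)C(C)(C)C)I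
F2 | step 11 | (3S,4Z)-6-[(tert-butyldiphenylsilyl)oxy]-5-iodohexa-1,4-dien-3-yl 2-(bromomethyl)prop-2-enoate | C=C[C@H](OC(=O)C(=C)CBr)/C=C(/CO[Si](c1ccccc1)(c1ccccc1)C(C)(C)C)I
F3 | step 11 | (5S)-3-(bromomethyl)-5-{(Z)-3-[(tert-butyldiphenylsilyl)oxy]-2-iodoprop-1-en-1-yl}furan-2(5H)-one | BrCC1=C[C@H](OC1=O)/C=C(/CO[Si](c1ccccc1)(c1ccccc1)C(C)(C)C)I
F4 | step 11 | (4R,5S)-4-[(1S,3R)-1,3-dihydroxy-3-methylpent-4-yn-1-yl]-5-{(Z)-3-[(tert-butyldiphenylsilyl)oxy]-2-iodoprop-1-en-1-yl}-3-methylideneoxolan-2-one | C=C1C(=O)O[C@H](/C=C(/CO[Si](c2ccccc2)(c2ccccc2)C(C)(C)C)I)[C@H]1[C@@H](O)C[C@@](C)(O)C#C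
F5 | step 11 | (1R,3R)-1-[(2S,3R)-2-{(Z)-3-[(tert-butyldiphenylsilyl)oxy]-2-iodoprop-1-en-1-yl}-4-methylidene-5-oxooxolan-3-yl]-3-hydroxy-3-methylpent-4-yn-1-yl 2-methylpropanoate | C=C1C(=O)O[C@H](/C=C(/CO[Si](c2ccccc2)(c2ccccc2)C(C)(C)C)I)[C@H]1[C@H](OC(=O)C(C)C)C[C@@](C)(O)C#C
F6 | step 12 | (3aS,4S,6R,10Z,11aR)-10-{[(tert-butyldiphenylsilyl)oxy]methyl}-6-methyl-3-methylidene-2,7-dioxo-2,3,3a,4,5,6,7,11a-octahydro-6,9-epoxycyclodeca[b]furan-4-yl methanesulfonate | C=C1C(=O)O[C@@H]2/C=C(/CO[Si](c4ccccc4)(c4ccccc4)C(C)(C)C)C3=CC(=O)[C@@](C)(C[C@H](OS(C)(=O)=O)[C@@H]12)O3
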